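**Plan**

1. Retrosynthesis: remove the C6 isovalerate, then cut C13=C14 (olefination of a C13 methyl ketone), C7–O (enolate oxidation) and ring B at C7=C8 (ring-closing metathesis of a C6 vinyl ketone onto a C8 isopropenyl group). Next cut the C5–C10 ring-fusion bond of ring A (lactone enolate Claisen), then C1–C2 (alkenyl–acyl coupling) and C9–C11 (enolate alkylation).
2. Enabling feature: quaternary C10 is bonded to C5, and C5 is α to the oxygenated carbon C6. With a C1=C2 bond in ring A, the array C6–C5–C10–C1=C2 is a γ,δ-unsaturated acid, the product of a [3,3] shift of a C6 ester enolate held on C2 through oxygen (a 6-alkenyl δ-lactone spanning C2–C6).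
3. Forward order: open chain (C9 branch point, alkyne, carboalumination, acylation) → δ-lactone → ring A (step 9) → ring B (step 11) → C7/C6 oxygenation → side chain → ester.
4. Stereochemistry: one CBS reduction sets the C2 carbinol; the boat [3,3] shift relays it to C10 and, provisionally, C5; C5 is then equilibrated to the trans fusion. 7α-OH and 6β-OH come from α-face attack on the rigid bicycle, 13E from the HWE reaction, and the racemic C9 centre disappears when C9 becomes sp2.

Key step: step 9

Remark: labdane numbering is used for all intermediates; α/β refer to the usual orientation with the C10 methyl β, and the SMILES define every configuration.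
Remark: C9 is deliberately uncontrolled (4–6, 10 and 11 racemic; 12–21 mixtures of C9 epimers, left open in the SMILES), because step 14 makes C9 sp2.

**Step 1**
Reactants: 1 ethyl 3-methylbut-2-enoate; 2 2-(2-bromoethyl)-2-methyl-1,3-dioxolane
Product: 4 ethyl 4-(2-methyl-1,3-dioxolan-2-yl)-2-(prop-1-en-2-yl)butanoate (racemic), via lithium dienolate 3 (not isolated)
Conditions: LDA, THF–DMPU, −78 °C; then 2, −78 → 0 °C
Reagents that add atoms: none
Why: Deconjugative α-alkylation of the extended ester dienolate by the primary bromide creates C9 and leaves the double bond as the isopropenyl group (future C7, C8, C17).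

**Step 2**
Reactants: 4 ethyl 4-(2-methyl-1,3-dioxolan-2-yl)-2-(prop-1-en-2-yl)butanoate
Product: 5 4-(2-methyl-1,3-dioxolan-2-yl)-2-(prop-1-en-2-yl)butanal
Conditions: DIBAL-H (1.05 equiv), CH2Cl2, −78 °C; Rochelle salt work-up
Reagents that add atoms: none
Why: Partial DIBAL-H reduction of an α-branched ester stops at the aldehyde at −78 °C; the β,γ-unsaturated aldehyde is used at once to avoid conjugation.

**Step 3**
Reactants: 5 4-(2-methyl-1,3-dioxolan-2-yl)-2-(prop-1-en-2-yl)butanal
Product: 6 2-methyl-2-[3-(prop-1-en-2-yl)pent-4-yn-1-yl]-1,3-dioxolane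
Conditions: TMSCHN2, LDA, THF, −78 °C → rt
Reagents that add atoms: (trimethylsilyl)diazomethane C[Si](C)(C)C=[N+]=[N-]
Why: Colvin rearrangement (addition of lithiated silyldiazomethane, Peterson elimination, 1,2-hydride shift of the alkylidene carbene) gives the terminal alkyne (future C10) without the alkoxide/methanol medium that could conjugate the aldehyde.

**Step 4**
Reactants: 7 3,3-dimethylglutaric anhydride
Product: 8 5-methoxy-3,3-dimethyl-5-oxopentanoic acid
Conditions: MeOH, reflux
Reagents that add atoms: methanol CO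
Why: Alcoholysis of the symmetrical cyclic anhydride can give only one half-ester.

**Step 5**
Reactants: 8 5-methoxy-3,3-dimethyl-5-oxopentanoic acid
Product: 9 methyl 5-chloro-3,3-dimethyl-5-oxopentanoate
Conditions: (COCl)2, cat. DMF, CH2Cl2, 0 °C → rt
Reagents that add atoms: oxalyl chloride O=C(Cl)C(=O)Cl
Why: Vilsmeier-type acid chloride formation activates the free acid and leaves the methyl ester untouched.

**Step 6**
Reactants: 6 2-methyl-2-[3-(prop-1-en-2-yl)pent-4-yn-1-yl]-1,3-dioxolane; 9 methyl 5-chloro-3,3-dimethyl-5-oxopentanoate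
Product: 11 methyl (6E)-3,3,7-trimethyl-10-(2-methyl-1,3-dioxolan-2-yl)-5-oxo-8-(prop-1-en-2-yl)dec-6-enoate, via alkenylalane 10 (not isolated)
Conditions: AlMe3 (2 equiv), Cp2ZrCl2 (10 mol%), H2O (1 equiv), CH2Cl2, −20 °C; volatiles removed; then 9, Pd(PPh3)4 (5 mol%), THF, 0 °C → rt
Reagents that add atoms: trimethylaluminium C[Al](C)C
Why: Zirconium-catalysed syn-methylalumination of the terminal alkyne (Negishi carboalumination, water-accelerated low-temperature variant to spare the ketal) places the C20 methyl and aluminium cis, and Pd-catalysed acylation of the alkenylalane with retention gives the (E)-enone with C9 trans to the carbonyl.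

**Step 7**
Reactants: 11 methyl (6E)-3,3,7-trimethyl-10-(2-methyl-1,3-dioxolan-2-yl)-5-oxo-8-(prop-1-en-2-yl)dec-6-enoate
Product: 12 methyl (5S,6E)-5-hydroxy-3,3,7-trimethyl-10-(2-methyl-1,3-dioxolan-2-yl)-8-(prop-1-en-2-yl)dec-6-enoate
Conditions: (R)-Me-CBS oxazaborolidine (20 mol%), catecholborane (1.8 equiv), toluene, −78 °C; MeOH quench
Reagents that add atoms: none
Why: Corey–Bakshi–Shibata reduction: the enone binds with its β,β-disubstituted alkenyl group as the large substituent, so the (R)-catalyst should give the (S)-allylic alcohol (C2), and catecholborane at −78 °C leaves the isopropenyl group, the ester and the ketal alone.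

**Step 8**
Reactants: 12 methyl (5S,6E)-5-hydroxy-3,3,7-trimethyl-10-(2-methyl-1,3-dioxolan-2-yl)-8-(prop-1-en-2-yl)dec-6-enoate
Product: 13 (6S)-4,4-dimethyl-6-[(1E)-2-methyl-5-(2-methyl-1,3-dioxolan-2-yl)-3-(prop-1-en-2-yl)pent-1-en-1-yl]oxan-2-one
Conditions: PPTS (10 mol%), toluene, 4 Å MS, 60 °C
Reagents that add atoms: none
Why: Acid-catalysed intramolecular transesterification to the δ-lactone is favoured by the gem-dimethyl (Thorpe–Ingold) effect and removal of methanol, and the carbinol C–O bond is not broken, so the (S) configuration is kept.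

**Step 9**
Reactants: 13 (6S)-4,4-dimethyl-6-[(1E)-2-methyl-5-(2-methyl-1,3-dioxolan-2-yl)-3-(prop-1-en-2-yl)pent-1-en-1-yl]oxan-2-one
Product: 16 (1R,2R)-2,6,6-trimethyl-2-[2-methyl-5-(2-methyl-1,3-dioxolan-2-yl)pent-1-en-3-yl]cyclohex-3-ene-1-carboxylic acid (ring A; C6 carboxyl cis to the C9 arm), via silyl ketene acetal 14 (not isolated), via silyl ester 15 (not isolated)
Conditions: LDA, THF, −78 °C; TBSCl, DMPU, −78 → 0 °C; toluene, 105 °C; then 1 M LiOH, THF, rt; 1 M HCl to pH 4, 0 °C
Reagents that add atoms: none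
Why: Enolisation at the only acidic site (the C5 methylene; the side-chain ketone is masked) and O-silylation give the cyclic silyl ketene acetal, in which C5=C6 and the C1=C10 alkene are joined through O–C2, and on heating a concerted suprafacial [3,3] shift forms C5–C10 and cleaves C2–O, contracting the δ-lactone to the ring A cyclohexene that carries C6 as a silyl ester (hydrolysed on work-up). The closest known reaction type is the Ireland–Claisen rearrangement of 6-alkenyl δ-lactone silyl ketene acetals to cycloalkene carboxylic acids. Ring A closes by this sigmatropic ring contraction; because the C3–C4 tether ties the ketene acetal carbon C5 to the allylic carbon C2, the six-centre array can only be a bicyclo[2.2.2]-like boat, so the new C1=C2 ring alkene is necessarily cis. C10 is set by chirality transfer from the (S)-carbinol C2 across the face of the (E)-alkene that the boat exposes (methyl cis to C2, C9 trans), which gives the target arrangement at C10; C5 is set by the ring-fixed ketene acetal geometry, which places the C6 carboxyl cis to the C9 arm (5-epi, corrected in step 13). The step needs the [3,3] shift to outrun fragmentation or 1,3-silyl migration of the congested ketene acetal, which the pre-organised boat and the robust TBS acetal are meant to secure, and no regiochemical question arises because there is one enolisable carbonyl and one allylic C–O bond.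

**Step 10**
Reactants: 16 (1R,2R)-2,6,6-trimethyl-2-[2-methyl-5-(2-methyl-1,3-dioxolan-2-yl)pent-1-en-3-yl]cyclohex-3-ene-1-carboxylic acid
Product: 18 1-{(1R,2R)-2,6,6-trimethyl-2-[2-methyl-5-(2-methyl-1,3-dioxolan-2-yl)pent-1-en-3-yl]cyclohex-3-en-1-yl}prop-2-en-1-one, via acid chloride 17 (not isolated)
Conditions: 1-chloro-N,N,2-trimethylprop-1-en-1-amine, CH2Cl2, 0 °C → rt; then tributyl(vinyl)stannane, BnPdCl(PPh3)2 (5 mol%), THF, 50 °C
Reagents that add atoms: tributyl(vinyl)stannane C=C[Sn](CCCC)(CCCC)CCCC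
Why: The acid chloride is made under neutral conditions with Ghosez's reagent (no HCl, ketal safe) and coupled with the vinylstannane in a Stille ketone synthesis, which tolerates the hindered α-carbon and brings in C7.

**Step 11**
Reactants: 18 1-{(1R,2R)-2,6,6-trimethyl-2-[2-methyl-5-(2-methyl-1,3-dioxolan-2-yl)pent-1-en-3-yl]cyclohex-3-en-1-yl}prop-2-en-1-one
Product: 19 (5R,10R)-14,15-dinorlabda-1,7-diene-6,13-dione 13-ethylene ketal (cis-fused: 5β-H and 10β-CH3)
Conditions: Hoveyda–Grubbs II catalyst (10 mol%), toluene, 80 °C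
Reagents that add atoms: none
Why: Ring-closing metathesis between the vinyl ketone and the isopropenyl group, held cis on ring A, closes the six-membered ring B as the 8-methyl-7-en-6-one with loss of ethylene, an enone RCM with a 1,1-disubstituted partner of the kind second-generation ruthenium catalysts effect, and the unstrained C1=C2 ring alkene should not take part.

**Step 12**
Reactants: 19 (5R,10R)-14,15-dinorlabda-1,7-diene-6,13-dione 13-ethylene ketal
Product: 20 (5R,10R)-14,15-dinorlabd-7-ene-6,13-dione 13-ethylene ketal (cis-fused: 5β-H)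
Conditions: H2 (1 atm), RhCl(PPh3)3 (10 mol%), benzene–EtOH, rt
Reagents that add atoms: none
Why: Homogeneous hydrogenation with Wilkinson's catalyst reduces the cis-disubstituted C1=C2 bond and leaves the trisubstituted conjugated C7=C8 bond untouched.

**Step 13**
Reactants: 20 (5R,10R)-14,15-dinorlabd-7-ene-6,13-dione 13-ethylene ketal
Product: 21 (5S,10R)-14,15-dinorlabd-7-ene-6,13-dione 13-ethylene ketal (trans-fused: 5α-H and 10β-CH3)
Conditions: NaOMe (0.3 equiv), MeOH, 40 °C
Reagents that add atoms: none
Why: Base-mediated equilibration through the C5(6) enolate should epimerise the ring-fusion carbon to the trans-decalone preferred in 6-oxo labdanes (5α-H anti to the 10β-methyl), and since the conjugated enone is already the stable double-bond isomer no alkene migration can compete (C9 may equilibrate too, without consequence).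

**Step 14**
Reactants: 21 (5S,10R)-14,15-dinorlabd-7-ene-6,13-dione 13-ethylene ketal
Product: 23 (5S,7S,10S)-7α-hydroxy-14,15-dinorlabd-8-ene-6,13-dione 13-ethylene ketal, via potassium dienolate 22 (not isolated)
Conditions: t-BuOK (1.5 equiv), THF–t-BuOH, 0 °C; then −78 °C, 2-(benzenesulfonyl)-3-phenyloxaziridine; NH4Cl quench
Reagents that add atoms: 2-(benzenesulfonyl)-3-phenyloxaziridine O=S(=O)(c1ccccc1)N1OC1c1ccccc1
Why: Under equilibrating conditions t-BuOK removes H-9 to give the linear dienolate (the thermodynamic enolate of a β-alkylcyclohexenone), and the N-sulfonyloxaziridine transfers oxygen to its α-carbon C7 (Davis enolate hydroxylation) from the α-face, opposite the axial C10 and C4β methyl groups, which leaves the double bond at C8=C9, removes the uncontrolled C9 centre and sets 7α-OH.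

**Step 15**
Reactants: 23 (5S,7S,10S)-7α-hydroxy-14,15-dinorlabd-8-ene-6,13-dione 13-ethylene ketal
Product: 24 (5S,6S,7S,10S)-6β,7α-dihydroxy-14,15-dinorlabd-8-en-13-one ethylene ketal
Conditions: Me4NBH(OAc)3 (5 equiv), MeCN–AcOH (1:1), −20 → 0 °C
Reagents that add atoms: none
Why: Hydroxyl-directed reduction (Evans–Saksena type): the acetoxyborohydride exchanges onto the 7α-hydroxyl and delivers hydride intramolecularly to the α-face of the C6 ketone, the face the two syn-axial methyl groups (C10, C4β) also leave open, so the axial 6β-alcohol trans to 7α-OH should result.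

**Step 16**
Reactants: 24 (5S,6S,7S,10S)-6β,7α-dihydroxy-14,15-dinorlabd-8-en-13-one ethylene ketal
Product: 25 6β,7α-dihydroxy-14,15-dinorlabd-8-en-13-one
Conditions: PPTS (20 mol%), acetone–H2O (10:1), rt → 40 °C
Reagents that add atoms: water O
Why: Mild acid-catalysed acetal hydrolysis frees the C13 methyl ketone under conditions the allylic diol should tolerate, and the trans-diaxial hydroxyls cannot form an acetonide.

**Step 17**
Reactants: 25 6β,7α-dihydroxy-14,15-dinorlabd-8-en-13-one
Product: 26 ethyl (13E)-6β,7α-dihydroxylabda-8,13-dien-15-oate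
Conditions: ethyl 2-[di(propan-2-yloxy)phosphoryl]acetate, NaH (sodium salt preformed, 3 equiv), THF, 0 → 40 °C
Reagents that add atoms: ethyl 2-[di(propan-2-yloxy)phosphoryl]acetate CCOC(=O)CP(=O)(OC(C)C)OC(C)C
Why: Horner–Wadsworth–Emmons olefination of the unhindered methyl ketone with a bulky phosphonoacetate should favour the (E)-enoate (C12 trans to the ester; any Z isomer removed by chromatography), and the weakly basic stabilised carbanion leaves the free diol alone.

**Step 18**
Reactants: 26 ethyl (13E)-6β,7α-dihydroxylabda-8,13-dien-15-oate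
Product: 27 (13E)-labda-8,13-diene-6β,7α,15-triol
Conditions: DIBAL-H (5 equiv), CH2Cl2, −78 °C; Rochelle salt work-up
Reagents that add atoms: none
Why: DIBAL-H 1,2-reduction of the α,β-unsaturated ester gives the primary allylic alcohol without touching either alkene.

**Step 19**
Reactants: 27 (13E)-labda-8,13-diene-6β,7α,15-triol
Product: 28 (13E)-7α,15-bis(triethylsilyloxy)labda-8,13-dien-6β-ol
Conditions: TESCl (2.3 equiv), imidazole, CH2Cl2, −20 → 0 °C
Reagents that add atoms: chlorotriethylsilane CC[Si](Cl)(CC)CC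
Why: Sterically controlled silylation: the primary allylic 15-OH and the allylic 7α-OH react, whereas the axial 6β-OH, flanked by the syn-axial C10 and C4β methyl groups, should stay free.

**Step 20**
Reactants: 28 (13E)-7α,15-bis(triethylsilyloxy)labda-8,13-dien-6β-ol
Product: 29 (13E)-7α,15-bis(triethylsilyloxy)labda-8,13-dien-6β-yl 3-methylbutanoate
Conditions: 3-methylbutanoic anhydride, DMAP (1.5 equiv), Et3N, toluene, 50 °C
Reagents that add atoms: 3-methylbutanoic anhydride CC(C)CC(=O)OC(=O)CC(C)C
Why: DMAP-catalysed acyl transfer (Steglich-type acylation) esterifies the only free, hindered secondary alcohol with retention at C6.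

**Step 21**
Reactants: 29 (13E)-7α,15-bis(triethylsilyloxy)labda-8,13-dien-6β-yl 3-methylbutanoate
Product: 30 (5S,6S,7S,10S,13E)-7α,15-dihydroxylabda-8,13-dien-6β-yl 3-methylbutanoate (CNP0173680.1)
Conditions: HF·pyridine, pyridine, THF, 0 °C → rt
Reagents that add atoms: none
Why: Buffered fluoride cleavage of both triethylsilyl ethers; the trans-diaxial 6β-ester/7α-hydroxyl relationship should prevent acyl migration and the buffered medium should spare the allylic alcohols.

**Compound list**

1 | ethyl 3-methylbut-2-enoate | CCOC(=O)C=C(C)C | starting material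
2 | 2-(2-bromoethyl)-2-methyl-1,3-dioxolane | CC1(CCBr)OCCO1 | starting material
3 | lithium 1-ethoxy-3-methylbuta-1,3-dien-1-olate (dienolate of 1, not isolated) | [Li+].[O-]C(OCC)=CC(C)=C | intermediate
4 | ethyl 4-(2-methyl-1,3-dioxolan-2-yl)-2-(prop-1-en-2-yl)butanoate (racemic) | CCOC(=O)C(CCC1(C)OCCO1)C(C)=C | intermediate
5 | 4-(2-methyl-1,3-dioxolan-2-yl)-2-(prop-1-en-2-yl)butanal (racemic) | O=CC(CCC1(C)OCCO1)C(C)=C | intermediate
6 | 2-methyl-2-[3-(prop-1-en-2-yl)pent-4-yn-1-yl]-1,3-dioxolane (racemic) | C#CC(CCC1(C)OCCO1)C(C)=C | intermediate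
7 | 3,3-dimethylglutaric anhydride (4,4-dimethyloxane-2,6-dione) | CC1(C)CC(=O)OC(=O)C1 | starting material
8 | 5-methoxy-3,3-dimethyl-5-oxopentanoic acid | COC(=O)CC(C)(C)CC(=O)O | intermediate
9 | methyl 5-chloro-3,3-dimethyl-5-oxopentanoate | COC(=O)CC(C)(C)CC(=O)Cl | intermediate
10 | dimethyl[(1E)-2-methyl-5-(2-methyl-1,3-dioxolan-2-yl)-3-(prop-1-en-2-yl)pent-1-en-1-yl]alumane (not isolated) | C[Al](C)/C=C(\C)C(CCC1(C)OCCO1)C(C)=C | intermediate
11 | methyl (6E)-3,3,7-trimethyl-10-(2-methyl-1,3-dioxolan-2-yl)-5-oxo-8-(prop-1-en-2-yl)dec-6-enoate (racemic) | COC(=O)CC(C)(C)CC(=O)/C=C(\C)C(CCC1(C)OCCO1)C(C)=C | intermediate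
12 | methyl (5S,6E)-5-hydroxy-3,3,7-trimethyl-10-(2-methyl-1,3-dioxolan-2-yl)-8-(prop-1-en-2-yl)dec-6-enoate (both C8 epimers) | COC(=O)CC(C)(C)C[C@H](O)/C=C(\C)C(CCC1(C)OCCO1)C(C)=C | intermediate
13 | (6S)-4,4-dimethyl-6-[(1E)-2-methyl-5-(2-methyl-1,3-dioxolan-2-yl)-3-(prop-1-en-2-yl)pent-1-en-1-yl]oxan-2-one (both C9 epimers) | O=C1CC(C)(C)C[C@@H](/C=C(\C)C(CCC2(C)OCCO2)C(C)=C)O1 | intermediate
14 | tert-butyldimethylsilyl ketene acetal of 13: (2S)-6-(tert-butyldimethylsilyloxy)-4,4-dimethyl-2-alkenyl-3,4-dihydro-2H-pyran (not isolated) | CC(C)(C)[Si](C)(C)OC1=CC(C)(C)C[C@@H](/C=C(\C)C(CCC2(C)OCCO2)C(C)=C)O1 | intermediate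
15 | tert-butyldimethylsilyl ester of 16 (not isolated) | CC(C)(C)[Si](C)(C)OC(=O)[C@@H]1C(C)(C)CC=C[C@]1(C)C(CCC2(C)OCCO2)C(C)=C | intermediate
16 | (1R,2R)-2,6,6-trimethyl-2-[2-methyl-5-(2-methyl-1,3-dioxolan-2-yl)pent-1-en-3-yl]cyclohex-3-ene-1-carboxylic acid (labdane C5 R, C10 R; both C9 epimers) | OC(=O)[C@@H]1C(C)(C)CC=C[C@]1(C)C(CCC2(C)OCCO2)C(C)=C | intermediate
17 | acid chloride of 16 (not isolated) | ClC(=O)[C@@H]1C(C)(C)CC=C[C@]1(C)C(CCC2(C)OCCO2)C(C)=C | intermediate
18 | 1-{(1R,2R)-2,6,6-trimethyl-2-[2-methyl-5-(2-methyl-1,3-dioxolan-2-yl)pent-1-en-3-yl]cyclohex-3-en-1-yl}prop-2-en-1-one | C=CC(=O)[C@@H]1C(C)(C)CC=C[C@]1(C)C(CCC2(C)OCCO2)C(C)=C | intermediate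
19 | (5R,10R)-14,15-dinorlabda-1,7-diene-6,13-dione 13-ethylene ketal (cis-fused, 5β-H; C9 epimers) | CC1=CC(=O)[C@@H]2C(C)(C)CC=C[C@]2(C)C1CCC3(C)OCCO3 | intermediate
20 | (5R,10R)-14,15-dinorlabd-7-ene-6,13-dione 13-ethylene ketal (cis-fused, 5β-H; C9 epimers) | CC1=CC(=O)[C@@H]2C(C)(C)CCC[C@]2(C)C1CCC3(C)OCCO3 | intermediate
21 | (5S,10R)-14,15-dinorlabd-7-ene-6,13-dione 13-ethylene ketal (trans-fused, 5α-H; C9 open) | CC1=CC(=O)[C@H]2C(C)(C)CCC[C@]2(C)C1CCC3(C)OCCO3 | intermediate
22 | potassium 6,8-dienolate of 21 (not isolated) | [K+].CC1=C(CCC3(C)OCCO3)[C@@]2(C)CCCC(C)(C)[C@@H]2C([O-])=C1 | intermediate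
23 | (5S,7S,10S)-7α-hydroxy-14,15-dinorlabd-8-ene-6,13-dione 13-ethylene ketal | CC1=C(CCC3(C)OCCO3)[C@@]2(C)CCCC(C)(C)[C@@H]2C(=O)[C@H]1O | intermediate
24 | (5S,6S,7S,10S)-6β,7α-dihydroxy-14,15-dinorlabd-8-en-13-one ethylene ketal | CC1=C(CCC3(C)OCCO3)[C@@]2(C)CCCC(C)(C)[C@@H]2[C@H](O)[C@H]1O | intermediate
25 | (5S,6S,7S,10S)-6β,7α-dihydroxy-14,15-dinorlabd-8-en-13-one | CC1=C(CCC(C)=O)[C@@]2(C)CCCC(C)(C)[C@@H]2[C@H](O)[C@H]1O | intermediate
26 | ethyl (13E)-6β,7α-dihydroxylabda-8,13-dien-15-oate | CC1=C(CC/C(C)=C/C(=O)OCC)[C@@]2(C)CCCC(C)(C)[C@@H]2[C@H](O)[C@H]1O | intermediate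
27 | (13E)-labda-8,13-diene-6β,7α,15-triol | CC1=C(CC/C(C)=C/CO)[C@@]2(C)CCCC(C)(C)[C@@H]2[C@H](O)[C@H]1O | intermediate
28 | (13E)-7α,15-bis(triethylsilyloxy)labda-8,13-dien-6β-ol | CC1=C(CC/C(C)=C/CO[Si](CC)(CC)CC)[C@@]2(C)CCCC(C)(C)[C@@H]2[C@H](O)[C@H]1O[Si](CC)(CC)CC | intermediate
29 | (13E)-7α,15-bis(triethylsilyloxy)labda-8,13-dien-6β-yl 3-methylbutanoate | CC1=C(CC/C(C)=C/CO[Si](CC)(CC)CC)[C@@]2(C)CCCC(C)(C)[C@@H]2[C@H](OC(=O)CC(C)C)[C@H]1O[Si](CC)(CC)CC | intermediate
30 | (5S,6S,7S,10S,13E)-7α,15-dihydroxylabda-8,13-dien-6β-yl 3-methylbutanoate (CNP0173680.1) | CC1=C(CC/C(C)=C/CO)[C@@]2(C)CCCC(C)(C)[C@@H]2[C@H](OC(=O)CC(C)C)[C@H]1O | target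

**Step count**

Total: 21 steps. Longest linear sequence: 19 steps (steps 1–3 and 6–21, from ethyl 3-methylbut-2-enoate); steps 4 and 5 form the short branch.

**Steps most likely to fail**

Step 9. The congested ketene acetal may fragment or undergo silyl migration before the strained boat is reached, so that the bond between C5 and the fully substituted C10 does not form. The fallback replaces the lactone boat by an open-chain chair rearrangement and closes ring A by metathesis; it sets out from alkyne 6 (through alane 10) and returns at acid 16. Alane 10 would be acetylated (acetyl chloride, Pd(PPh3)4) to (3E)-4-methyl-7-(2-methyl-1,3-dioxolan-2-yl)-5-(prop-1-en-2-yl)hept-3-en-2-one F1. This would be reduced with the (S)-Me-CBS catalyst and catecholborane to (2R,3E)-4-methyl-7-(2-methyl-1,3-dioxolan-2-yl)-5-(prop-1-en-2-yl)hept-3-en-2-ol F2. F2 would be esterified (DCC, DMAP) with 3,3-dimethylhex-5-enoic acid (C=CCC(C)(C)CC(=O)O) to the 3,3-dimethylhex-5-enoate ester F3. An open-chain Ireland–Claisen rearrangement (LDA, THF–HMPA, TBSCl, then warming; Z(O)-enolate, chair transition state) should give the open-chain diene acid F4, with C5 and C10 configured as in 16 and the former carbinol carbon left as a disposable (E)-propenyl group. Ring-closing metathesis between that propenyl group and the terminal vinyl group would then close ring A and deliver 16.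

Step 14. Proton removal may occur at C5 or at the C8 methyl group instead of C9, or oxygen may be transferred to the γ-carbon C9. The fallback fixes the enol regiochemistry under acid and uses a different oxidant; it sets out from enone 21 and returns at hydroxy ketone 23. Enol acetylation under thermodynamic control (isopropenyl acetate, cat. TsOH) would give the linear 6-acetoxy-14,15-dinorlabda-6,8-dien-13-one ethylene ketal F5. Catalytic OsO4 with NMO should then attack the less hindered enol acetate double bond (C6=C7) from the α-face, and the osmate collapses with loss of acetate to 23.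

Step 11. The hindered, electron-poor vinyl ketone may fail to load onto ruthenium and be consumed by intermolecular metathesis instead of ring closure. The fallback closes ring B by electrophilic acylation of the isopropenyl group; it sets out from acid chloride 17 and returns at enone 19. Treatment of 17 with Me2AlCl (CH2Cl2, −78 °C; aliphatic Friedel–Crafts acylation with an HCl-scavenging Lewis acid) should give the cis-fused (5R,10R)-14,15-dinorlabda-1,8(17)-diene-6,13-dione 13-ethylene ketal F6. DBU (CH2Cl2, rt) then moves the exocyclic double bond into conjugation to give 19.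

**Further compounds**

F1 | step 9 | (3E)-4-methyl-7-(2-methyl-1,3-dioxolan-2-yl)-5-(prop-1-en-2-yl)hept-3-en-2-one | CC(=O)/C=C(\C)C(CCC1(C)OCCO1)C(C)=C
F2 | step 9 | (2R,3E)-4-methyl-7-(2-methyl-1,3-dioxolan-2-yl)-5-(prop-1-en-2-yl)hept-3-en-2-ol | C[C@@H](O)/C=C(\C)C(CCC1(C)OCCO1)C(C)=C
F3 | step 9 | (2R,3E)-4-methyl-7-(2-methyl-1,3-dioxolan-2-yl)-5-(prop-1-en-2-yl)hept-3-en-2-yl 3,3-dimethylhex-5-enoate | C=CCC(C)(C)CC(=O)O[C@H](C)/C=C(\C)C(CCC1(C)OCCO1)C(C)=C
F4 | step 9 | 3-methyl-2-(2-methylpent-4-en-2-yl)-6-(2-methyl-1,3-dioxolan-2-yl)-3-[(1E)-prop-1-en-1-yl]-4-(prop-1-en-2-yl)hexanoic acid (C2 and C3 configured as C5 and C10 of 16) | OC(=O)[C@H](C(C)(C)CC=C)[C@](C)(/C=C/C)C(CCC1(C)OCCO1)C(C)=C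
F5 | step 14 | 6-acetoxy-14,15-dinorlabda-6,8-dien-13-one ethylene ketal | CC1=C(CCC3(C)OCCO3)[C@@]2(C)CCCC(C)(C)[C@@H]2C(OC(C)=O)=C1
F6 | step 11 | (5R,10R)-14,15-dinorlabda-1,8(17)-diene-6,13-dione 13-ethylene ketal (cis-fused) | C=C1CC(=O)[C@@H]2C(C)(C)CC=C[C@]2(C)C1CCC3(C)OCCO3
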